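**Retrosynthetic overview**
1. Target 14 ⇒ bis(N‑Boc) imide 13 ⇒ diamide 12: both CH2OH groups are reduced 8‑aminoquinoline amide carbonyls, and the phenols are carried as pivalates.
2. Key disconnection: both C(sp3)–aryl bonds (C2–Ar and C5–Ar) of 12 are made in one operation by twofold amide‑directed palladium‑catalysed C–H arylation of the C2‑symmetric trans‑diamide 8 with aryl iodide 10.
3. Each cis‑fused palladacycle places an aryl group cis to its own amide, so the single 3,4‑trans element of 8 dictates the 2,3‑cis/3,4‑trans/4,5‑cis pattern of the target.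
4. 8 ⇒ (3R,4R)‑tetrahydrofuran‑3,4‑dicarboxylic acid 5 ⇒ di‑(−)‑menthyl succinate 1 + bis(chloromethyl) ether 2.
5. Ring order: the tetrahydrofuran is the only ring formed and is made first (step 1); both arene rings come intact from 4‑iodo‑2‑methoxyphenol 9.

Assumption: the name is taken to mean exactly the given SMILES, which I read as (2S,3S,4S,5S) with 2,3‑cis, 3,4‑trans, 4,5‑cis; step 1 is assumed to show the same facial sense as the known dialkylations of the same dienolate with α,ω‑dihaloalkanes (if not, the ester from (+)‑menthol is used).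

**Step 1**
Reactants: 1 di‑(−)‑menthyl succinate; 2 bis(chloromethyl) ether
Product: 4 bis[(1R,2S,5R)‑menthyl] (3R,4R)‑tetrahydrofuran‑3,4‑dicarboxylate, via dilithium dienolate 3 (not isolated)
Conditions: lithium 2,2,6,6‑tetramethylpiperidide (LiTMP, 2.2 equiv), THF, −78 °C, 1 h; then 2 (1.05 equiv, regulated carcinogen, closed system), −78 to 0 °C; recrystallise
Reagents that add atoms: lithium 2,2,6,6‑tetramethylpiperidide, [Li]N1C(C)(C)CCCC1(C)C (its lithium enters intermediate 3 only; the CH2OCH2 unit comes from reactant 2)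
Why: Proposed new method: extension of the known asymmetric double alkylation of the dimenthyl succinate dienolate with α,ω‑dihaloalkanes (closest known reaction type, an enolate dialkylation/annulation) to an α‑chloro ether bis‑electrophile, in which C‑alkylation by the very reactive ClCH2O unit is followed by 5‑exo‑tet closure of the remaining enolate while the menthyl groups shield the same faces as in the carbocyclic cases, so the trans‑(3R,4R) diester is expected (spatially the same as the (1S,2S)‑cycloalkane diesters from this auxiliary, the descriptor changing only because of the ring oxygen).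

**Step 2**
Reactants: 4 bis[(1R,2S,5R)‑menthyl] (3R,4R)‑tetrahydrofuran‑3,4‑dicarboxylate
Product: 5 (3R,4R)‑tetrahydrofuran‑3,4‑dicarboxylic acid
Conditions: KOH (10%), MeOH–H2O 9:1, 65 °C; then aq. HCl to pH 1, NaCl, EtOAc extraction
Reagents that add atoms: potassium hydroxide, [K+].[OH-] (supplies the hydroxyl oxygen of each CO2H)
Why: Ester saponification (BAc2) as used for the analogous dimenthyl cycloalkane‑1,2‑dicarboxylates; no stereocentre is formed, the trans‑diacid is the thermodynamically preferred isomer, the first‑formed carboxylate suppresses enolisation, and the ring oxygen cannot be expelled from an enolate because that would be a reverse 5‑endo‑trig process.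

**Step 3**
Reactants: 5 (3R,4R)‑tetrahydrofuran‑3,4‑dicarboxylic acid; 6 8‑aminoquinoline (two equivalents are incorporated, one per carboxyl group)
Product: 8 (3R,4R)‑N3,N4‑di(quinolin‑8‑yl)tetrahydrofuran‑3,4‑dicarboxamide, via diacid dichloride 7 (not isolated)
Conditions: (COCl)2 (2.5 equiv), DMF (cat.), CH2Cl2, 0 °C to rt, evaporate; then 6 (2.2 equiv), pyridine (3 equiv), CH2Cl2, 0 °C to rt; ee checked by chiral HPLC, recrystallise
Reagents that add atoms: oxalyl chloride, O=C(Cl)C(=O)Cl (its chlorine enters intermediate 7 only)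
Why: Acid chloride formation (DMF/Vilsmeier catalysis) followed by Schotten–Baumann‑type amidation of both acyl chlorides, each by one molecule of 6; the trans‑diacid cannot close to a trans‑fused anhydride and the weak base pyridine avoids ketene formation, so C3 and C4 keep their configuration.

**Step 4**
Reactants: 9 4‑iodo‑2‑methoxyphenol
Product: 10 4‑iodo‑2‑methoxyphenyl pivalate
Conditions: PivCl, Et3N, DMAP (cat.), CH2Cl2, 0 °C to rt
Reagents that add atoms: pivaloyl chloride, CC(C)(C)C(Cl)=O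
Why: DMAP‑catalysed O‑acylation of the phenol; the pivalate survives the silver‑mediated arylation, makes the arene a poor donor for benzylic ionisation, and is removed by hydride in step 7.

**Step 5**
Reactants: 8 (3R,4R)‑N3,N4‑di(quinolin‑8‑yl)tetrahydrofuran‑3,4‑dicarboxamide; 10 4‑iodo‑2‑methoxyphenyl pivalate (two equivalents are incorporated)
Product: 12 (2S,3R,4R,5S)‑2,5‑bis[3‑methoxy‑4‑(pivaloyloxy)phenyl]‑N3,N4‑di(quinolin‑8‑yl)tetrahydrofuran‑3,4‑dicarboxamide, via monoarylated diamide 11 (not isolated)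
Conditions: 10 (6 equiv), Pd(OAc)2 (20 mol %), AgOAc (4.5 equiv), PivOH (1 equiv), toluene, 110 °C, 36 h
Reagents that add atoms: none
Why: Proposed new method: twofold 8‑aminoquinoline‑directed C(sp3)–H arylation (closest known reaction type: Daugulis‑type palladium‑catalysed β‑methylene arylation of aminoquinoline amides, cis‑selective on cyclobutane, pyrrolidine, tetrahydrofuran and benzodioxane carboxamides), in which each N,N‑chelated divalent palladium amidate activates the cis C–H bond of its neighbouring OCH2 group through a cis‑fused five‑membered palladacycle (the other β‑carbon is a methine, which is far less prone to palladation), and oxidative addition of 10 to tetravalent palladium followed by C–C reductive elimination with retention puts each aryl group cis to its amide, relaying the fixed 3,4‑trans relationship into the 2,3‑cis/4,5‑cis (2S,5S) configuration.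

**Step 6**
Reactants: 12 (2S,3R,4R,5S)‑2,5‑bis[3‑methoxy‑4‑(pivaloyloxy)phenyl]‑N3,N4‑di(quinolin‑8‑yl)tetrahydrofuran‑3,4‑dicarboxamide
Product: 13 di‑tert‑butyl N,N'‑{[(2S,3R,4R,5S)‑2,5‑bis[3‑methoxy‑4‑(pivaloyloxy)phenyl]tetrahydrofuran‑3,4‑diyl]dicarbonyl}bis[N‑(quinolin‑8‑yl)carbamate]
Conditions: Boc2O (6 equiv), DMAP (1 equiv), MeCN, 50 °C
Reagents that add atoms: di‑tert‑butyl dicarbonate, CC(C)(C)OC(=O)OC(=O)OC(C)(C)C
Why: DMAP‑catalysed N‑acylation (Boc activation) turns the secondary amides into twisted N‑acyl carbamates that can be cleaved under mild conditions; no stereocentre is touched.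

**Step 7**
Reactants: 13 di‑tert‑butyl N,N'‑{[(2S,3R,4R,5S)‑2,5‑bis[3‑methoxy‑4‑(pivaloyloxy)phenyl]tetrahydrofuran‑3,4‑diyl]dicarbonyl}bis[N‑(quinolin‑8‑yl)carbamate]
Product: 14 4,4'‑[(2S,3S,4S,5S)‑3,4‑bis(hydroxymethyl)tetrahydrofuran‑2,5‑diyl]bis(2‑methoxyphenol) (the target)
Conditions: LiAlH4 (6 equiv), THF, 0 °C to rt; aq. KNaC4H4O6 (Rochelle salt) work‑up at pH 7
Reagents that add atoms: none
Why: Hydride reduction of the activated N‑acyl carbamates (acyl C–N cleavage to the aldehyde and on to the primary alcohol) together with reductive cleavage of both aryl pivalates; hydride addition is faster than enolisation so the cis C2/C3 and C4/C5 relationships survive, and the neutral work‑up avoids acid‑catalysed benzylic epimerisation of the p‑hydroxybenzyl ether (C3 and C4 change descriptor from R to S only through CIP priorities).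

**Compound list**
1 | di‑(−)‑menthyl succinate, bis[(1R,2S,5R)‑5‑methyl‑2‑(propan‑2‑yl)cyclohexyl] butanedioate | CC(C)[C@@H]1CC[C@@H](C)C[C@H]1OC(=O)CCC(=O)O[C@@H]1C[C@H](C)CC[C@H]1C(C)C | starting material
2 | bis(chloromethyl) ether | ClCOCCl | starting material
3 | dilithium dienolate of 1 | CC(C)[C@@H]1CC[C@@H](C)C[C@H]1OC(O[Li])=CC=C(O[Li])O[C@@H]1C[C@H](C)CC[C@H]1C(C)C | intermediate (not isolated)
4 | bis[(1R,2S,5R)‑menthyl] (3R,4R)‑tetrahydrofuran‑3,4‑dicarboxylate (trans) | C1OC[C@H](C(=O)O[C@@H]2C[C@H](C)CC[C@H]2C(C)C)[C@H]1C(=O)O[C@@H]3C[C@H](C)CC[C@H]3C(C)C | intermediate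
5 | (3R,4R)‑tetrahydrofuran‑3,4‑dicarboxylic acid | C1OC[C@H](C(=O)O)[C@H]1C(=O)O | intermediate
6 | 8‑aminoquinoline | Nc1cccc2cccnc12 | starting material
7 | (3R,4R)‑tetrahydrofuran‑3,4‑dicarbonyl dichloride | C1OC[C@H](C(Cl)=O)[C@H]1C(Cl)=O | intermediate (not isolated)
8 | (3R,4R)‑N3,N4‑di(quinolin‑8‑yl)tetrahydrofuran‑3,4‑dicarboxamide | C1OC[C@H](C(=O)Nc2cccc3cccnc23)[C@H]1C(=O)Nc1cccc2cccnc12 | intermediate
9 | 4‑iodo‑2‑methoxyphenol | COc1cc(I)ccc1O | starting material
10 | 4‑iodo‑2‑methoxyphenyl pivalate | COc1cc(I)ccc1OC(=O)C(C)(C)C | intermediate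
11 | (2S,3R,4R)‑2‑[3‑methoxy‑4‑(pivaloyloxy)phenyl]‑N3,N4‑di(quinolin‑8‑yl)tetrahydrofuran‑3,4‑dicarboxamide (aryl cis to the C3 amide) | COc1cc([C@H]2OC[C@H](C(=O)Nc3cccc4cccnc34)[C@H]2C(=O)Nc2cccc3cccnc23)ccc1OC(=O)C(C)(C)C | intermediate (not isolated)
12 | (2S,3R,4R,5S)‑2,5‑bis[3‑methoxy‑4‑(pivaloyloxy)phenyl]‑N3,N4‑di(quinolin‑8‑yl)tetrahydrofuran‑3,4‑dicarboxamide (each aryl cis to its neighbouring amide, amides trans) | COc1cc([C@H]2O[C@H](c3ccc(OC(=O)C(C)(C)C)c(OC)c3)[C@H](C(=O)Nc3cccc4cccnc34)[C@H]2C(=O)Nc2cccc3cccnc23)ccc1OC(=O)C(C)(C)C | intermediate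
13 | di‑tert‑butyl N,N'‑{[(2S,3R,4R,5S)‑2,5‑bis[3‑methoxy‑4‑(pivaloyloxy)phenyl]tetrahydrofuran‑3,4‑diyl]dicarbonyl}bis[N‑(quinolin‑8‑yl)carbamate] | COc1cc([C@H]2O[C@H](c3ccc(OC(=O)C(C)(C)C)c(OC)c3)[C@H](C(=O)N(C(=O)OC(C)(C)C)c3cccc4cccnc34)[C@H]2C(=O)N(C(=O)OC(C)(C)C)c2cccc3cccnc23)ccc1OC(=O)C(C)(C)C | intermediate
14 | 4,4'‑[(2S,3S,4S,5S)‑3,4‑bis(hydroxymethyl)tetrahydrofuran‑2,5‑diyl]bis(2‑methoxyphenol) | COc1cc([C@H]2O[C@H](c3ccc(O)c(OC)c3)[C@H](CO)[C@H]2CO)ccc1O | target

**Step count**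
Total steps: 7. Longest linear sequence: 6 (steps 1, 2, 3, 5, 6, 7); step 4 is a one‑step side branch.

**Three steps most likely to fail**

Step 5 (twofold C–H arylation). The likely problems are sequestration of palladium by the two bidentate auxiliaries acting together as an N4 ligand, or a sluggish α‑oxy C–H activation. The fallback gives up the strongly chelating auxiliaries for a weakly coordinating acidic amide with an external ligand. It sets out from diacid 5 (through the same dichloride 7), which is condensed with two equivalents of 2,3,5,6‑tetrafluoro‑4‑(trifluoromethyl)aniline to give (3R,4R)‑N3,N4‑bis[2,3,5,6‑tetrafluoro‑4‑(trifluoromethyl)phenyl]tetrahydrofuran‑3,4‑dicarboxamide F1. Arylation of this monodentate amide with 10 (Pd(OAc)2, a 2‑alkoxyquinoline or 2‑picoline ligand, Ag2CO3, 110 °C) gives, by the same cis‑palladation logic, (2S,3R,4R,5S)‑2,5‑bis[3‑methoxy‑4‑(pivaloyloxy)phenyl]‑N3,N4‑bis[2,3,5,6‑tetrafluoro‑4‑(trifluoromethyl)phenyl]tetrahydrofuran‑3,4‑dicarboxamide F2. Boc2O/DMAP converts it into di‑tert‑butyl N,N'‑{[(2S,3R,4R,5S)‑2,5‑bis[3‑methoxy‑4‑(pivaloyloxy)phenyl]tetrahydrofuran‑3,4‑diyl]dicarbonyl}bis{N‑[2,3,5,6‑tetrafluoro‑4‑(trifluoromethyl)phenyl]carbamate} F3, and LiAlH4 as in step 7 brings the route back at target 14.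

Step 1 (dienolate dialkylation with the α‑chloro ether). O‑alkylation, oligomerisation or an unexpected facial sense are possible. The fallback replaces the auxiliary‑controlled annulation by a stereospecific cycloaddition followed by resolution. It sets out from 8‑aminoquinoline 6, two equivalents of which react with fumaryl chloride and pyridine to give (2E)‑N1,N4‑di(quinolin‑8‑yl)but‑2‑enediamide F4. Suprafacial [3+2] cycloaddition of the parent carbonyl ylide (from chloromethyl (trimethylsilyl)methyl ether and CsF in MeCN) to this E‑alkene gives the racemic trans‑diamide, that is 8 together with its enantiomer (3S,4S)‑N3,N4‑di(quinolin‑8‑yl)tetrahydrofuran‑3,4‑dicarboxamide F5. Preparative chromatography on a chiral stationary phase removes F5, and the route is rejoined at 8.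

Step 7 (reductive removal of both auxiliaries with retention of the cis relationships). Hydride attack at the Boc carbonyl or partial epimerisation could intervene. The fallback hydrolyses first and reduces afterwards. It sets out from 13: LiOH/H2O2 in THF–H2O at 0 °C, then excess LiOH at rt to cleave the pivalates and a Na2SO3 quench, gives (2S,3R,4R,5S)‑2,5‑bis(4‑hydroxy‑3‑methoxyphenyl)tetrahydrofuran‑3,4‑dicarboxylic acid F6, whose carboxylates no longer epimerise. BH3·SMe2 in THF then reduces both acids and the route comes back at target 14.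

**Further compounds**
F1 | step 5 | (3R,4R)‑N3,N4‑bis[2,3,5,6‑tetrafluoro‑4‑(trifluoromethyl)phenyl]tetrahydrofuran‑3,4‑dicarboxamide | C1OC[C@H](C(=O)Nc2c(F)c(F)c(C(F)(F)F)c(F)c2F)[C@H]1C(=O)Nc1c(F)c(F)c(C(F)(F)F)c(F)c1F
F2 | step 5 | (2S,3R,4R,5S)‑2,5‑bis[3‑methoxy‑4‑(pivaloyloxy)phenyl]‑N3,N4‑bis[2,3,5,6‑tetrafluoro‑4‑(trifluoromethyl)phenyl]tetrahydrofuran‑3,4‑dicarboxamide | COc1cc([C@H]2O[C@H](c3ccc(OC(=O)C(C)(C)C)c(OC)c3)[C@H](C(=O)Nc3c(F)c(F)c(C(F)(F)F)c(F)c3F)[C@H]2C(=O)Nc2c(F)c(F)c(C(F)(F)F)c(F)c2F)ccc1OC(=O)C(C)(C)C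
F3 | step 5 | di‑tert‑butyl N,N'‑{[(2S,3R,4R,5S)‑2,5‑bis[3‑methoxy‑4‑(pivaloyloxy)phenyl]tetrahydrofuran‑3,4‑diyl]dicarbonyl}bis{N‑[2,3,5,6‑tetrafluoro‑4‑(trifluoromethyl)phenyl]carbamate} | COc1cc([C@H]2O[C@H](c3ccc(OC(=O)C(C)(C)C)c(OC)c3)[C@H](C(=O)N(C(=O)OC(C)(C)C)c3c(F)c(F)c(C(F)(F)F)c(F)c3F)[C@H]2C(=O)N(C(=O)OC(C)(C)C)c2c(F)c(F)c(C(F)(F)F)c(F)c2F)ccc1OC(=O)C(C)(C)C
F4 | step 1 | (2E)‑N1,N4‑di(quinolin‑8‑yl)but‑2‑enediamide | O=C(/C=C/C(=O)Nc1cccc2cccnc12)Nc1cccc2cccnc12
F5 | step 1 | (3S,4S)‑N3,N4‑di(quinolin‑8‑yl)tetrahydrofuran‑3,4‑dicarboxamide | C1OC[C@@H](C(=O)Nc2cccc3cccnc23)[C@@H]1C(=O)Nc1cccc2cccnc12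
F6 | step 7 | (2S,3R,4R,5S)‑2,5‑bis(4‑hydroxy‑3‑methoxyphenyl)tetrahydrofuran‑3,4‑dicarboxylic acid | COc1cc([C@H]2O[C@H](c3ccc(O)c(OC)c3)[C@H](C(=O)O)[C@H]2C(=O)O)ccc1O
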